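**Retrosynthetic overview**

1. Target 19 ⇐ britannilactone 18 (free C1 and C6 hydroxyls) by double acetylation. Numbering used below: C1 = CH2O, C4 = side-chain CH(CH3), C5=C10 = ring alkene, C6 = CH–O next to it, C7 = ring-fusion CH, C8 = lactone CH–O, C11=C13 = exocyclic alkene, C12 = lactone C=O.
2. 18 ⇐ C6–C7 bond: intramolecular Barbier addition of a 2-(methoxycarbonyl)allylindium (C13–C11–C7) to the C6 aldehyde. Enabling feature: C6 is a carbinol carbon lying between the C5=C10 alkene and C7, and C7 carries the C11(=C13H2)–C12 acrylate unit (a homoallylic-alcohol retron). O8 sits δ to C6, so the aldehyde can be stored as the six-membered lactol O8–C6 of a 3,6-dihydro-2H-pyran; that ring locks C6 and C9 cis on C5=C10 and releases O8–H for indium binding and lactonisation.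
3. Lactol allyl bromide 14/15 ⇐ Baylis–Hillman reaction and SN2′ bromination on aldehyde 11 ⇐ glyoxylate hetero-Diels–Alder adduct 10 (sets C8, builds the dihydropyran) ⇐ 1-silyloxy diene 8.
4. 8 ⇐ enal 5 ⇐ (S)-citronellal 1 (supplies the C4 stereocentre; C1 by alkene cleavage; C9, C10 and C14 from acetone dimethyl ketal).
5. Ring order: dihydropyran (step 5, temporary) → cyclohexene (step 9, C6–C7) → γ-lactone (step 9, O8–C12); the dihydropyran is consumed in step 9.

Key step: step 9

Remark: it is assumed that, of the two cis-γ-lactones open to the all-cis diol ester 17, the one to O8 (the 8,12-olide of the natural series) is the one that forms and persists under mild acid.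

**Step 1**
Reactants: 1 (S)-citronellal
Product: 2 trimethyl{[(3S)-3,7-dimethylocta-1,6-dien-1-yl]oxy}silane (E/Z mixture)
Conditions: TMSCl, Et3N, DMF, 80 °C
Reagents that add atoms: trimethylsilyl chloride, C[Si](C)(C)Cl
Why: Thermodynamic silyl enol ether formation of an enolisable aldehyde; the methyl-bearing stereocentre is β to the carbonyl and is not touched.

**Step 2**
Reactants: 2 trimethyl{[(3S)-3,7-dimethylocta-1,6-dien-1-yl]oxy}silane; 3 2,2-dimethoxypropane
Product: 5 (3S)-3,7-dimethyl-2-(propan-2-ylidene)oct-6-enal, via β-methoxy aldehyde 4 (not isolated)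
Conditions: TMSOTf (5 mol %), CH2Cl2, −78 °C; then DBU, 0 °C to rt
Reagents that add atoms: none
Why: Mukaiyama-type addition of the enol silane to the oxocarbenium ion of the ketal, then E1cB loss of methanol, should give the conjugated tetrasubstituted enal; its two β-methyl groups are equivalent, so no alkene geometry has to be set here.

**Step 3**
Reactants: 5 (3S)-3,7-dimethyl-2-(propan-2-ylidene)oct-6-enal
Product: 7 (3S)-6-hydroxy-3-methyl-2-(propan-2-ylidene)hexanal, via dialdehyde 6 (not isolated)
Conditions: OsO4 (2 mol %), NaIO4, 2,6-lutidine, dioxane/H2O, rt; then NaBH4 (0.3 equiv), EtOH/CH2Cl2, −78 °C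
Reagents that add atoms: osmium tetroxide, O=[Os](=O)(=O)=O (carrier of the new oxygen); sodium periodate, [Na+].[O-]I(=O)(=O)=O (its terminal source)
Why: Lemieux–Johnson cleavage, in which OsO4 should dihydroxylate the electron-rich trisubstituted alkene much faster than the electron-poor tetrasubstituted enal alkene, followed by low-temperature borohydride reduction of the unhindered saturated aldehyde in preference to the hindered conjugated one.

**Step 4**
Reactants: 7 (3S)-6-hydroxy-3-methyl-2-(propan-2-ylidene)hexanal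
Product: 8 (1E)-1-[(tert-butyldimethylsilyl)oxy]-2-[(2S)-5-[(tert-butyldimethylsilyl)oxy]pentan-2-yl]-3-methylbuta-1,3-diene
Conditions: TBSOTf (2.3 equiv), Et3N, CH2Cl2, −78 to 0 °C
Reagents that add atoms: tert-butyldimethylsilyl trifluoromethanesulfonate, CC(C)(C)[Si](C)(C)OS(=O)(=O)C(F)(F)F
Why: Silyl triflate/amine soft enolisation silylates the primary alcohol and γ-deprotonates the O-silylated enal to the 1-silyloxy diene; the s-trans enal (favoured by the cis β-methyl group) should give mainly the 1E enol ether, and the side-chain C–H next to the α-carbon is not acidic.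

**Step 5**
Reactants: 8 (1E)-1-[(tert-butyldimethylsilyl)oxy]-2-[(2S)-5-[(tert-butyldimethylsilyl)oxy]pentan-2-yl]-3-methylbuta-1,3-diene; 9 ethyl glyoxylate
Product: 10 ethyl (2R)-6-[(tert-butyldimethylsilyl)oxy]-5-[(2S)-5-[(tert-butyldimethylsilyl)oxy]pentan-2-yl]-4-methyl-3,6-dihydro-2H-pyran-2-carboxylate (acetal carbon not controlled)
Conditions: [Cu((R,R)-tBu-box)](SbF6)2 (10 mol %), 3 Å MS, CH2Cl2, −78 to −40 °C
Reagents that add atoms: none
Why: Lewis acid-catalysed hetero-Diels–Alder reaction of a 1-oxygenated diene with glyoxylate chelated to the C2-symmetric divalent copper bis(oxazoline) complex; the diene terminus remote from oxygen should attack the re face of the bound aldehyde and set C8 as R, and ring closure fixes C6 and C9 cis on the future C5=C10 alkene.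

**Step 6**
Reactants: 10 ethyl (2R)-6-[(tert-butyldimethylsilyl)oxy]-5-[(2S)-5-[(tert-butyldimethylsilyl)oxy]pentan-2-yl]-4-methyl-3,6-dihydro-2H-pyran-2-carboxylate
Product: 11 (2R)-6-[(tert-butyldimethylsilyl)oxy]-5-[(2S)-5-[(tert-butyldimethylsilyl)oxy]pentan-2-yl]-4-methyl-3,6-dihydro-2H-pyran-2-carbaldehyde
Conditions: DIBAL-H (iBu2AlH, 1.1 equiv), CH2Cl2, −78 °C; aq. KNaC4H4O6
Reagents that add atoms: none
Why: Low-temperature DIBAL-H reduction of an α-alkoxy ester should stop at the chelated aluminium hemiacetal and release the aldehyde on work-up; the silyl acetal and silyl ether are inert and C8 is not exposed to base.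

**Step 7**
Reactants: 11 (2R)-6-[(tert-butyldimethylsilyl)oxy]-5-[(2S)-5-[(tert-butyldimethylsilyl)oxy]pentan-2-yl]-4-methyl-3,6-dihydro-2H-pyran-2-carbaldehyde; 12 methyl acrylate
Product: 13 methyl 2-{hydroxy[(2R)-6-[(tert-butyldimethylsilyl)oxy]-5-[(2S)-5-[(tert-butyldimethylsilyl)oxy]pentan-2-yl]-4-methyl-3,6-dihydro-2H-pyran-2-yl]methyl}prop-2-enoate (carbinol epimers)
Conditions: DABCO (0.5 equiv), dioxane/H2O, rt
Reagents that add atoms: none
Why: Morita–Baylis–Hillman reaction, for which α-alkoxy aldehydes are among the most reactive acceptors; the new carbinol centre (C7) is inconsequential because it becomes sp2 in the next step.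

**Step 8**
Reactants: 13 methyl 2-{hydroxy[(2R)-6-[(tert-butyldimethylsilyl)oxy]-5-[(2S)-5-[(tert-butyldimethylsilyl)oxy]pentan-2-yl]-4-methyl-3,6-dihydro-2H-pyran-2-yl]methyl}prop-2-enoate
Product: 14 methyl (2Z)-2-(bromomethyl)-3-[(2R)-6-[(tert-butyldimethylsilyl)oxy]-5-[(2S)-5-[(tert-butyldimethylsilyl)oxy]pentan-2-yl]-4-methyl-3,6-dihydro-2H-pyran-2-yl]prop-2-enoate
Conditions: NBS, Me2S (premixed), CH2Cl2, −20 to 0 °C
Reagents that add atoms: N-bromosuccinimide, O=C1CCC(=O)N1Br
Why: Corey–Kim-type activation of the allylic alcohol as an alkoxysulfonium salt and SN2′ delivery of bromide should give the rearranged, thermodynamically preferred (Z)-2-(bromomethyl)alk-2-enoate, the usual allylic transposition of Baylis–Hillman alcohols under neutral conditions.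

**Step 9**
Reactants: 14 methyl (2Z)-2-(bromomethyl)-3-[(2R)-6-[(tert-butyldimethylsilyl)oxy]-5-[(2S)-5-[(tert-butyldimethylsilyl)oxy]pentan-2-yl]-4-methyl-3,6-dihydro-2H-pyran-2-yl]prop-2-enoate
Product: 18 britannilactone, via lactol bromide 15 (not isolated), via open-chain hydroxy enal 16 (not isolated), via diol ester 17 (not isolated)
Conditions: 1 M aq. HCl/THF (1:5), 0 °C to rt; then dilution with THF/H2O to 0.005 M, In powder (2 equiv), rt; then extractive work-up, PPTS (cat.), CH2Cl2, rt to 40 °C
Reagents that add atoms: none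
Why: Dilute acid strips both silyl groups and the lactol 15 equilibrates with the (Z)-δ-hydroxy enal 16, whose C5=C10 geometry is inherited from the dihydropyran ring; indium metal inserts into the allylic C–Br bond and the 2-(methoxycarbonyl)allylindium adds through its γ-carbon (C7) to the C6 aldehyde (Barbier allylation with allylic transposition), which closes the cyclohexene and creates the exocyclic methylene, and the all-cis diol ester 17 then lactonises. The closest known reaction types are the indium-mediated 2-(alkoxycarbonyl)allylation of unprotected lactols in dilute aqueous acid and the intramolecular zinc-, chromium- or indium-mediated cyclisation of ω-formyl 2-(bromomethyl)alk-2-enoates to carbocycle-fused α-methylene-γ-butyrolactones. The carbocycle closes in a 6-exo-trig mode (C=O exocyclic) through a chair-like six-membered Zimmerman–Traxler array (In, C13, C11, C7, C6, O6) fused to the half-chair of the forming ring, and the lactone closes by 5-exo-trig attack of O8 on the ester carbonyl C12 with loss of methanol. C6 relative to C7 is controlled by the Z geometry of the allyl unit (C8 cis to the CH2In carbon, hence axial in the chair, with the aldehyde substituent C5 equatorial), which should give the syn adduct with O6 cis to C11; C7 relative to C8 is controlled by the C8 stereocentre from step 5, whose free hydroxyl binds indium and takes the inside position while the tether carbon C9 points outside, so that C6 arrives on the face that leaves C11 cis to O8 and the 6,7,8-all-cis triad results. The step needs intramolecular rather than intermolecular addition (high dilution, six-membered ring), γ- rather than α-attack of the allyl unit (six- versus eight-membered ring), and acylation of O8 rather than O6 (O6 lies between the fully substituted C5 and C7, and the syn-1,3-diol can exchange the acyl group under the acidic conditions).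

**Step 10**
Reactants: 18 britannilactone
Product: 19 1,6-O,O-diacetylbritannilactone
Conditions: Ac2O, pyridine, DMAP (cat.), CH2Cl2, 0 °C to rt
Reagents that add atoms: acetic anhydride, CC(=O)OC(C)=O
Why: DMAP-catalysed acylation of the primary C1 hydroxyl and the hindered allylic C6 hydroxyl; no stereocentre is affected.

**Compound list**

1 | (S)-citronellal, (3S)-3,7-dimethyloct-6-enal | O=CC[C@@H](C)CCC=C(C)C | starting material
2 | trimethyl{[(3S)-3,7-dimethylocta-1,6-dien-1-yl]oxy}silane (E/Z) | C[Si](C)(C)OC=C[C@@H](C)CCC=C(C)C | intermediate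
3 | 2,2-dimethoxypropane | COC(C)(C)OC | starting material
4 | (3S)-2-(2-methoxypropan-2-yl)-3,7-dimethyloct-6-enal (C2 epimers) | O=CC([C@@H](C)CCC=C(C)C)C(C)(C)OC | intermediate
5 | (3S)-3,7-dimethyl-2-(propan-2-ylidene)oct-6-enal | O=CC(=C(C)C)[C@@H](C)CCC=C(C)C | intermediate
6 | (3S)-3-methyl-2-(propan-2-ylidene)hexanedial | O=CC(=C(C)C)[C@@H](C)CCC=O | intermediate
7 | (3S)-6-hydroxy-3-methyl-2-(propan-2-ylidene)hexanal | O=CC(=C(C)C)[C@@H](C)CCCO | intermediate
8 | (1E)-1-[(tert-butyldimethylsilyl)oxy]-2-[(2S)-5-[(tert-butyldimethylsilyl)oxy]pentan-2-yl]-3-methylbuta-1,3-diene | CC(C)(C)[Si](C)(C)O/C=C(/C(C)=C)[C@@H](C)CCCO[Si](C)(C)C(C)(C)C | intermediate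
9 | ethyl glyoxylate | CCOC(=O)C=O | starting material
10 | ethyl (2R)-6-[(tert-butyldimethylsilyl)oxy]-5-[(2S)-5-[(tert-butyldimethylsilyl)oxy]pentan-2-yl]-4-methyl-3,6-dihydro-2H-pyran-2-carboxylate | CCOC(=O)[C@H]1CC(C)=C([C@@H](C)CCCO[Si](C)(C)C(C)(C)C)C(O[Si](C)(C)C(C)(C)C)O1 | intermediate
11 | (2R)-6-[(tert-butyldimethylsilyl)oxy]-5-[(2S)-5-[(tert-butyldimethylsilyl)oxy]pentan-2-yl]-4-methyl-3,6-dihydro-2H-pyran-2-carbaldehyde | O=C[C@H]1CC(C)=C([C@@H](C)CCCO[Si](C)(C)C(C)(C)C)C(O[Si](C)(C)C(C)(C)C)O1 | intermediate
12 | methyl acrylate | C=CC(=O)OC | starting material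
13 | methyl 2-{hydroxy[(2R)-6-silyloxy-5-[(2S)-5-silyloxypentan-2-yl]-4-methyl-3,6-dihydro-2H-pyran-2-yl]methyl}prop-2-enoate (silyl = tert-butyldimethylsilyl; carbinol epimers) | C=C(C(=O)OC)C(O)[C@H]1CC(C)=C([C@@H](C)CCCO[Si](C)(C)C(C)(C)C)C(O[Si](C)(C)C(C)(C)C)O1 | intermediate
14 | methyl (2Z)-2-(bromomethyl)-3-[(2R)-6-silyloxy-5-[(2S)-5-silyloxypentan-2-yl]-4-methyl-3,6-dihydro-2H-pyran-2-yl]prop-2-enoate (silyl = tert-butyldimethylsilyl) | BrC/C(=C\[C@H]1CC(C)=C([C@@H](C)CCCO[Si](C)(C)C(C)(C)C)C(O[Si](C)(C)C(C)(C)C)O1)C(=O)OC | intermediate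
15 | methyl (2Z)-2-(bromomethyl)-3-[(2R)-6-hydroxy-5-[(2S)-5-hydroxypentan-2-yl]-4-methyl-3,6-dihydro-2H-pyran-2-yl]prop-2-enoate (lactol) | BrC/C(=C\[C@H]1CC(C)=C([C@@H](C)CCCO)C(O)O1)C(=O)OC | intermediate
16 | methyl (2Z,4R,6Z,8S)-2-(bromomethyl)-7-formyl-4,11-dihydroxy-6,8-dimethylundeca-2,6-dienoate (ring-opened tautomer of 15) | BrC/C(=C\[C@H](O)C/C(C)=C(\C=O)[C@@H](C)CCCO)C(=O)OC | intermediate
17 | methyl 2-[(1R,2R,6R)-2,6-dihydroxy-3-[(2S)-5-hydroxypentan-2-yl]-4-methylcyclohex-3-en-1-yl]prop-2-enoate (all-cis) | C=C(C(=O)OC)[C@@H]1[C@H](O)CC(C)=C([C@@H](C)CCCO)[C@@H]1O | intermediate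
18 | britannilactone (configuration of 19, both acetyl groups replaced by H) | C=C1C(=O)O[C@@H]2CC(C)=C([C@@H](C)CCCO)[C@H](O)[C@H]12 | intermediate
19 | 1,6-O,O-diacetylbritannilactone | C=C1C(=O)O[C@@H]2CC(C)=C([C@@H](C)CCCOC(C)=O)[C@H](OC(C)=O)[C@H]12 | target

**Step count and risks**

Total step count: 10. Longest linear sequence: 10 steps from (S)-citronellal 1.

Steps most likely to fail:

Step 9. The allylindium may attack the face of its C7 terminus that puts C11 trans to O8 if the C8 hydroxyl does not bind the metal, and the acyl group may end on O6 instead of O8. Fallback (lactone formed first so that a ring fixes the fusion, C6 then corrected by redox), setting out from 13 and returning at 18: 13 is treated with aq. HCl/THF and then PPTS, so that desilylation, lactol opening and lactonisation of O8 onto the ester give the 4-hydroxy-3-methylidene-γ-butyrolactone carrying the free (Z)-enal, hydroxy lactone F1. NBS/Me2S converts its allylic alcohol with transposition into the 3-(bromomethyl)butenolide F2 (the saturated primary alcohol returns unchanged on aqueous work-up). Zn dust in THF/aq. NH4Cl closes the cyclohexene; the tether can reach only one face of the butenolide, so the 7,8-cis fusion is enforced, and the closed chair transition state of this E-locked allylzinc is expected to give mainly the C6 epimer, 6-epi-britannilactone F3. MnO2 oxidises its allylic alcohol to the enone F4, and NaBH4/CeCl3·7H2O in MeOH at −78 °C should deliver hydride from the convex face and return 18.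

Step 5. Face discrimination at the glyoxylate carbonyl may be insufficient, or silyl transfer may divert the reaction to an open-chain vinylogous aldol product. Fallback (auxiliary control in place of catalyst control), setting out from 8 and returning at 11: 8 is combined with (1S,2R)-2-phenylcyclohexyl glyoxylate under Eu(fod)3 catalysis, a mild promoter of concerted cycloaddition that keeps silyl acetals intact; the auxiliary is chosen to shield the si face and should give the (1S,2R)-2-phenylcyclohexyl ester F5. DIBAL-H at −78 °C then releases the auxiliary alcohol and gives 11.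

Step 7. The amine-catalysed addition may be slow enough for base-mediated epimerisation at C8 of the α-alkoxy aldehyde to compete. Fallback (aldol addition and selenoxide elimination in place of amine catalysis), setting out from 11 and returning at 13: the lithium enolate of methyl 3-(phenylselanyl)propanoate (LiN(iPr)2, THF, −78 °C) adds to 11 within minutes to give the β-hydroxy selenide F6; oxidation with H2O2/pyridine in CH2Cl2 at 0 °C and syn-elimination of the selenoxide give 13.

**Further compounds**

F1 | step 9 | (5R)-4-hydroxy-3-methylidene-5-[(2Z,4S)-3-formyl-7-hydroxy-2,4-dimethylhept-2-en-1-yl]oxolan-2-one | C=C1C(O)[C@@H](C/C(C)=C(\C=O)[C@@H](C)CCCO)OC1=O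
F2 | step 9 | (5R)-3-(bromomethyl)-5-[(2Z,4S)-3-formyl-7-hydroxy-2,4-dimethylhept-2-en-1-yl]furan-2(5H)-one | BrCC1=C[C@@H](C/C(C)=C(\C=O)[C@@H](C)CCCO)OC1=O
F3 | step 9 | 6-epi-britannilactone | C=C1C(=O)O[C@@H]2CC(C)=C([C@@H](C)CCCO)[C@@H](O)[C@H]12
F4 | step 9 | 6-oxo analogue of britannilactone (enone) | C=C1C(=O)O[C@@H]2CC(C)=C([C@@H](C)CCCO)C(=O)[C@H]12
F5 | step 5 | (1S,2R)-2-phenylcyclohexyl ester analogue of 10 | O=C(O[C@H]1CCCC[C@@H]1c1ccccc1)[C@H]1CC(C)=C([C@@H](C)CCCO[Si](C)(C)C(C)(C)C)C(O[Si](C)(C)C(C)(C)C)O1
F6 | step 7 | methyl 3-hydroxy-2-[(phenylselanyl)methyl]-3-[(2R)-6-silyloxy-5-[(2S)-5-silyloxypentan-2-yl]-4-methyl-3,6-dihydro-2H-pyran-2-yl]propanoate (silyl = tert-butyldimethylsilyl) | COC(=O)C(C[Se]c1ccccc1)C(O)[C@H]1CC(C)=C([C@@H](C)CCCO[Si](C)(C)C(C)(C)C)C(O[Si](C)(C)C(C)(C)C)O1
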